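## Retrosynthetic overview

- Kanzonol E is a flavone (rings A/C = 4H-chromen-4-one, ring B = aryl on C2) with a prenyl group on C6 next to the 7-OH and a 2,2-dimethyl-2H-pyran fused across C3'–C4' of ring B.
- Enabling feature: each C5 unit sits on a ring carbon ortho to a phenolic oxygen (C6/O7 in ring A; C3'/O4' in ring B, where C3' and C5' are equivalent). The pyran atoms O–CMe2–CH=CH–C3'–C4' are those of an O4'–CMe2–C≡CH ether after a [3,3] shift, and the C6 prenyl is an O7–CMe2–CH=CH2 ether after a [3,3] shift.
- Key disconnection: kanzonol E ⇒ its isomer, the 7-O-(1,1-dimethylallyl)/4'-O-(1,1-dimethylpropargyl) bis-ether of 7,4'-dihydroxyflavone. One thermal operation makes the C6–C and C3'–C bonds and then the pyran O–C bond.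
- Bis-ether ⇒ 7,4'-dihydroxyflavone by two O-alkylations with the same C5 chloride (differentiated by phenol acidity and a Lindlar reduction); flavone ⇒ isoliquiritigenin ⇒ 2,4-dihydroxyacetophenone + 4-hydroxybenzaldehyde.
- Ring order: rings A and B are purchased, ring C (pyranone) is closed in step 2, and the 2H-pyran ring of the chromene is closed last, in step 6.

Key step: step 6

Assumption: kanzonol E has no stereocentre (the pyran sp3 carbon and the prenyl terminus each carry two methyl groups, and the pyran C=C is cis by ring constraint), so the "single enantiomer" is the one achiral constitution shown and no asymmetric step is planned.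

## Route

Step 1
Reactants: 1 2,4-dihydroxyacetophenone; 2 4-hydroxybenzaldehyde
Product: 3 isoliquiritigenin, (E)-1-(2,4-dihydroxyphenyl)-3-(4-hydroxyphenyl)prop-2-en-1-one
Conditions: KOH (60% aq, 10 equiv), EtOH, rt→50 °C; then 2 M HCl
Reagents that add atoms: none
Why: Claisen–Schmidt (crossed aldol) condensation, in which the acetophenone enolate adds to the non-enolisable aldehyde and E1cB loss of water gives the conjugated enone in its thermodynamic (E) geometry; excess hydroxide keeps the phenols as phenoxides, which slows but should not prevent the condensation.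

Step 2
Reactants: 3 isoliquiritigenin
Product: 5 7,4'-dihydroxyflavone, via rac-liquiritigenin 4 (not isolated)
Conditions: I2 (10 mol%), DMSO, 130 °C
Reagents that add atoms: none
Why: Iodine-catalysed oxidative cyclisation of a 2'-hydroxychalcone in DMSO, in which 6-endo oxa-Michael closure gives flavanone 4, which is α-iodinated and loses HI to the flavone while DMSO reoxidises HI to I2; free phenols should be tolerated.

Step 3
Reactants: 5 7,4'-dihydroxyflavone; 6 3-chloro-3-methylbut-1-yne
Product: 7 4'-hydroxy-7-(2-methylbut-3-yn-2-yloxy)flavone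
Conditions: 6 (1.1 equiv), K2CO3 (1.1 equiv), KI (20 mol%), CuI (5 mol%), acetone, 50 °C, N2
Reagents that add atoms: 3-chloro-3-methylbut-1-yne (6), CC(C)(Cl)C#C
Why: Copper-assisted O-alkylation of a phenoxide with a tertiary propargylic chloride; with about one equivalent of carbonate the 7-OH (a vinylogous carboxylic acid para to the C4 carbonyl, the more acidic phenol) should be ionised and etherified in preference to the 4'-OH.

Step 4
Reactants: 7 4'-hydroxy-7-(2-methylbut-3-yn-2-yloxy)flavone
Product: 8 4'-hydroxy-7-(2-methylbut-3-en-2-yloxy)flavone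
Conditions: H2 (1 atm), Lindlar catalyst (Pd/CaCO3, Pb-poisoned), quinoline, EtOAc, rt
Reagents that add atoms: none
Why: Lindlar semihydrogenation, in which the poisoned palladium adds one equivalent of H2 to the terminal alkyne and stops at the alkene, leaving the flavone C2=C3 bond and the tertiary C–O bond untouched.

Step 5
Reactants: 8 4'-hydroxy-7-(2-methylbut-3-en-2-yloxy)flavone; 6 3-chloro-3-methylbut-1-yne
Product: 9 7-(2-methylbut-3-en-2-yloxy)-4'-(2-methylbut-3-yn-2-yloxy)flavone
Conditions: 6 (3 equiv), K2CO3 (2 equiv), KI (20 mol%), CuI (5 mol%), acetone, 50 °C, N2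
Reagents that add atoms: 3-chloro-3-methylbut-1-yne (6), CC(C)(Cl)C#C
Why: The same copper-assisted O-propargylation, now on the only remaining phenol; the 1,1-dimethylallyl ether is stable to carbonate in acetone at 50 °C, well below the onset of its Claisen rearrangement.

Step 6
Reactants: 9 7-(2-methylbut-3-en-2-yloxy)-4'-(2-methylbut-3-yn-2-yloxy)flavone
Product: 13 kanzonol E, via prenylphenol 10 (not isolated), via allenylphenol 11 (not isolated), via ortho-quinone methide 12 (not isolated)
Conditions: PhNEt2 (degassed), 130 °C then 195 °C, Ar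
Reagents that add atoms: none
Why: At 130 °C the tertiary allyl ether on O7 undergoes an aromatic Claisen rearrangement ([3,3], chair transition state; closest known reaction type: ortho-Claisen of aryl 1,1-dimethylallyl ethers), which inverts the allyl unit so that its CH2 terminus bonds to C6 and, after enolisation of the dearomatised keto tautomer, gives the 6-prenyl-7-hydroxy compound 10. At 195 °C the 4'-O-propargyl ether follows the known thermal chromene cascade of aryl 1,1-dimethylpropargyl ethers: a [3,3] shift to C3' and enolisation give allenylphenol 11, a [1,5]-H shift from O–H to the central allene carbon gives the (Z)-ortho-quinone methide 12, and a thermal disrotatory oxa-6π electrocyclisation (O–C bond between the quinone-methide oxygen and the CMe2 terminus) closes the six-membered 2H-pyran ring and rearomatises ring B. No stereocentre is formed, because the pyran sp3 carbon carries two methyl groups, its C=C is cis by ring constraint and the prenyl C=C ends in two identical methyls. Regiochemistry on ring B needs no control, because C3' and C5' are equivalent by rotation about the C2–C1' bond and both are unsubstituted CH. On ring A the shift must go to C6 and not to C8; this is expected because C8 is wedged between O7 and the ring oxygen O1 and should be avoided by the bulky tertiary allyl ether, as in the related 7-(1,1-dimethylallyloxy)benzopyran-2-ones, for which the linear 6-prenyl phenol is the reported main product. Chemoselectivity between the two ethers rests on the lower onset temperature of the tertiary allyl shift (staged heating), and the basic amine solvent should suppress ionisation of the ether and acid-catalysed cyclisation of the ortho-prenyl phenol onto its own OH.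

## Compound list

1 | 2,4-dihydroxyacetophenone, 1-(2,4-dihydroxyphenyl)ethanone | CC(=O)c1ccc(O)cc1O | starting material
2 | 4-hydroxybenzaldehyde | O=Cc1ccc(O)cc1 | starting material
3 | isoliquiritigenin, (E)-1-(2,4-dihydroxyphenyl)-3-(4-hydroxyphenyl)prop-2-en-1-one | O=C(/C=C/c1ccc(O)cc1)c1ccc(O)cc1O | intermediate
4 | rac-liquiritigenin, 7-hydroxy-2-(4-hydroxyphenyl)chroman-4-one (racemic) | O=C1CC(c2ccc(O)cc2)Oc2cc(O)ccc21 | intermediate
5 | 7,4'-dihydroxyflavone, 7-hydroxy-2-(4-hydroxyphenyl)-4H-chromen-4-one | O=c1cc(-c2ccc(O)cc2)oc2cc(O)ccc12 | intermediate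
6 | 3-chloro-3-methylbut-1-yne | CC(C)(Cl)C#C | starting material
7 | 2-(4-hydroxyphenyl)-7-(2-methylbut-3-yn-2-yloxy)-4H-chromen-4-one | C#CC(C)(C)Oc1ccc2c(=O)cc(-c3ccc(O)cc3)oc2c1 | intermediate
8 | 2-(4-hydroxyphenyl)-7-(2-methylbut-3-en-2-yloxy)-4H-chromen-4-one | C=CC(C)(C)Oc1ccc2c(=O)cc(-c3ccc(O)cc3)oc2c1 | intermediate
9 | 7-(2-methylbut-3-en-2-yloxy)-2-[4-(2-methylbut-3-yn-2-yloxy)phenyl]-4H-chromen-4-one | C=CC(C)(C)Oc1ccc2c(=O)cc(-c3ccc(OC(C)(C)C#C)cc3)oc2c1 | intermediate
10 | 7-hydroxy-6-(3-methylbut-2-en-1-yl)-2-[4-(2-methylbut-3-yn-2-yloxy)phenyl]-4H-chromen-4-one | CC(C)=CCc1cc2c(=O)cc(-c3ccc(OC(C)(C)C#C)cc3)oc2cc1O | intermediate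
11 | 7-hydroxy-2-[4-hydroxy-3-(3-methylbuta-1,2-dien-1-yl)phenyl]-6-(3-methylbut-2-en-1-yl)-4H-chromen-4-one | CC(C)=CCc1cc2c(=O)cc(-c3ccc(O)c(C=C=C(C)C)c3)oc2cc1O | intermediate
12 | 7-hydroxy-6-(3-methylbut-2-en-1-yl)-2-[(3Z)-3-(3-methylbut-2-en-1-ylidene)-4-oxocyclohexa-1,5-dien-1-yl]-4H-chromen-4-one | CC(C)=CCc1cc2c(=O)cc(C3=C/C(=C/C=C(C)C)C(=O)C=C3)oc2cc1O | intermediate
13 | kanzonol E, 2-(2,2-dimethyl-2H-chromen-6-yl)-7-hydroxy-6-(3-methylbut-2-en-1-yl)-4H-chromen-4-one | CC(C)=CCc1cc2c(=O)cc(-c3ccc4c(c3)C=CC(C)(C)O4)oc2cc1O | target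

## Step count and risks

Total step count: 6. Longest linear sequence: 6 steps (1 → 3 → 5 → 7 → 8 → 9 → 13).

Steps most likely to fail:

1. Step 6. The ring-A [3,3] shift may deliver the allyl unit to C8 as well as C6, or the tertiary allyl ether may ionise and lose isoprene before it rearranges. Fallback: the C6–C bond is made by cross-coupling at a carbon fixed by halogenation of the acetophenone, and only the propargyl half of the cascade is kept as the last ring closure. It sets out from 1 and comes back to the route at 13. NBS (MeCN, 0 °C) should brominate 1 para to the chelated 2-OH to give 1-(5-bromo-2,4-dihydroxyphenyl)ethanone F1. Claisen–Schmidt condensation with 2 (KOH, EtOH) gives (E)-1-(5-bromo-2,4-dihydroxyphenyl)-3-(4-hydroxyphenyl)prop-2-en-1-one F2, and I2/DMSO gives 6-bromo-7-hydroxy-2-(4-hydroxyphenyl)-4H-chromen-4-one F3. The more acidic, bromine-flanked 7-OH is masked with MOMCl/i-Pr2NEt (1 equiv) as 6-bromo-2-(4-hydroxyphenyl)-7-(methoxymethoxy)-4H-chromen-4-one F4. O-alkylation with 6 (K2CO3, KI, CuI, acetone) gives 6-bromo-7-(methoxymethoxy)-2-[4-(2-methylbut-3-yn-2-yloxy)phenyl]-4H-chromen-4-one F5. Heating in PhNEt2 at 195 °C closes the pyran ring to 6-bromo-2-(2,2-dimethyl-2H-chromen-6-yl)-7-(methoxymethoxy)-4H-chromen-4-one F6. Stille coupling with tributyl(3-methylbut-2-en-1-yl)stannane (Pd(PPh3)4, DMF, 90 °C) gives 2-(2,2-dimethyl-2H-chromen-6-yl)-7-(methoxymethoxy)-6-(3-methylbut-2-en-1-yl)-4H-chromen-4-one F7, and dilute HCl in MeOH (rt) removes the MOM group to give 13.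

2. Step 3. Discrimination between the two phenols may be insufficient, so that 4'-O-alkylation and double alkylation compete with 7-O-alkylation. Fallback: the discrimination is moved from alkylation to deacylation, where the 7-O-acyl group of a flavone is the most labile. It sets out from 5 and comes back to the route at 7. Ac2O/pyridine gives 4-(7-acetoxy-4-oxo-4H-chromen-2-yl)phenyl acetate F8. PhSH/imidazole in NMP at 0 °C should remove only the 7-O-acetyl group to give 4-(7-hydroxy-4-oxo-4H-chromen-2-yl)phenyl acetate F9. Alkylation of the single free phenol with 6 (K2CO3, KI, CuI, acetone) gives 4-[7-(2-methylbut-3-yn-2-yloxy)-4-oxo-4H-chromen-2-yl]phenyl acetate F10, and K2CO3/MeOH at 0 °C cleaves the remaining acetate to give 7.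

3. Step 4. The hydrogenation may run on to the tert-pentyl ether, or the propargylic/allylic C–O bond may be hydrogenolysed. Fallback: the 1,1-dimethylallyl ether is made directly by Pd(0)-catalysed O-allylation (Tsuji–Trost type, tertiary ether as kinetic product), so that no alkyne has to be reduced. It sets out from 5 and comes back to the route at 8. 2-Methylbut-3-en-2-ol is converted with n-BuLi/Boc2O into tert-butyl 2-methylbut-3-en-2-yl carbonate F11. Compound 5 is then treated with F11 and Pd(PPh3)4 (cat.) in THF at 0 °C; the tert-butoxide released on ionisation deprotonates the more acidic 7-OH, whose phenoxide should attack the more substituted allyl terminus to give 8.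

Further compounds
F1 | step 6 | 1-(5-bromo-2,4-dihydroxyphenyl)ethanone | CC(=O)c1cc(Br)c(O)cc1O
F2 | step 6 | (E)-1-(5-bromo-2,4-dihydroxyphenyl)-3-(4-hydroxyphenyl)prop-2-en-1-one | O=C(/C=C/c1ccc(O)cc1)c1cc(Br)c(O)cc1O
F3 | step 6 | 6-bromo-7-hydroxy-2-(4-hydroxyphenyl)-4H-chromen-4-one | O=c1cc(-c2ccc(O)cc2)oc2cc(O)c(Br)cc12
F4 | step 6 | 6-bromo-2-(4-hydroxyphenyl)-7-(methoxymethoxy)-4H-chromen-4-one | COCOc1cc2oc(-c3ccc(O)cc3)cc(=O)c2cc1Br
F5 | step 6 | 6-bromo-7-(methoxymethoxy)-2-[4-(2-methylbut-3-yn-2-yloxy)phenyl]-4H-chromen-4-one | COCOc1cc2oc(-c3ccc(OC(C)(C)C#C)cc3)cc(=O)c2cc1Br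
F6 | step 6 | 6-bromo-2-(2,2-dimethyl-2H-chromen-6-yl)-7-(methoxymethoxy)-4H-chromen-4-one | COCOc1cc2oc(-c3ccc4c(c3)C=CC(C)(C)O4)cc(=O)c2cc1Br
F7 | step 6 | 2-(2,2-dimethyl-2H-chromen-6-yl)-7-(methoxymethoxy)-6-(3-methylbut-2-en-1-yl)-4H-chromen-4-one | COCOc1cc2oc(-c3ccc4c(c3)C=CC(C)(C)O4)cc(=O)c2cc1CC=C(C)C
F8 | step 3 | 4-(7-acetoxy-4-oxo-4H-chromen-2-yl)phenyl acetate | CC(=O)Oc1ccc(-c2cc(=O)c3ccc(OC(C)=O)cc3o2)cc1
F9 | step 3 | 4-(7-hydroxy-4-oxo-4H-chromen-2-yl)phenyl acetate | CC(=O)Oc1ccc(-c2cc(=O)c3ccc(O)cc3o2)cc1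
F10 | step 3 | 4-[7-(2-methylbut-3-yn-2-yloxy)-4-oxo-4H-chromen-2-yl]phenyl acetate | CC(=O)Oc1ccc(-c2cc(=O)c3ccc(OC(C)(C)C#C)cc3o2)cc1
F11 | step 4 | tert-butyl 2-methylbut-3-en-2-yl carbonate | C=CC(C)(C)OC(=O)OC(C)(C)C
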